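**Plan**
- Retrosynthesis: the benzyl ethers and the C4 methyl ether (back from the ketone) are adjusted last. Ring C of unit 1 is then cut at C4–C3 and O1–C2, the styryl arm at C3''–Cα, and the aryl group at C2''–C1'''.
- Enabling feature: in unit 1, O1 and C4 both sit on ring A (at C8a and C4a), so O1–C8a–C4a–C4 can be delivered as an ortho-quinone methide. C2–C3, with the aryl group on C2 and unit 2 on C3, is an E-styrene hanging from C3''.
- Forward order: ring C of unit 2 (chromone), then the C2'' aryl group, then the C3'' styryl arm, then ring C of unit 1 by [4+2], then C4 oxidation and hydrogenolysis.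
- Stereochemistry: C2'' comes from a chiral rhodium catalyst and C3'' is set trans to it in the alkenylation. C3 comes from the alkene face chosen by C3'' with a matched chiral acid, C2 from the E alkene, and C4 is erased.

Key step: step 8

Assumption: the (S)-bisphosphine of step 3 is taken to give the 2S flavanone (cyclohexenone model of the Hayashi–Miyaura reaction); if a test run shows the opposite sense, the catalyst antipode is used. The acid of step 8 is defined as the enantiomer that a test run shows to be the matched one.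

**Step 1**
Reactants: 1 2',4',6'-trihydroxyacetophenone
Product: 2 1-[2,4-bis(benzyloxy)-6-hydroxyphenyl]ethanone
Conditions: BnBr (2.1 equiv), K2CO3, DMF, 0 °C → rt
Reagents that add atoms: benzyl bromide BrCc1ccccc1
Why: Williamson etherification should take the two free hydroxyl groups and leave the one that is hydrogen-bonded to the acetyl group.

**Step 2**
Reactants: 2 1-[2,4-bis(benzyloxy)-6-hydroxyphenyl]ethanone
Product: 4 5,7-bis(benzyloxy)-4H-chromen-4-one, via enaminone 3 (not isolated)
Conditions: Me2NCH(OMe)2, toluene, 95 °C; then conc. HCl, CH2Cl2, rt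
Reagents that add atoms: N,N-dimethylformamide dimethyl acetal COC(OC)N(C)C
Why: Enaminone formation at the methyl ketone followed by acid-promoted addition of the phenol and loss of dimethylamine is the standard chromone synthesis from 2'-hydroxyacetophenones.

**Step 3**
Reactants: 4 5,7-bis(benzyloxy)-4H-chromen-4-one; 5 4-(benzyloxy)phenylboronic acid
Product: 6 (2S)-5,7-bis(benzyloxy)-2-[4-(benzyloxy)phenyl]chroman-4-one
Conditions: [Rh(OH)(cod)]2 (1.5 mol %), (S)-6,6'-dimethoxy-2,2'-bis[bis(3,4,5-trifluorophenyl)phosphino]biphenyl (3.3 mol %), 5 (2 equiv), toluene/H2O, 25 °C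
Reagents that add atoms: none
Why: The Hayashi–Miyaura asymmetric 1,4-addition of arylboronic acids to chromones should set C2'' through the chiral bisphosphine, and the electron-poor ligand and neutral medium should suppress ring opening and 1,2-addition.

**Step 4**
Reactants: 6 (2S)-5,7-bis(benzyloxy)-2-[4-(benzyloxy)phenyl]chroman-4-one
Product: 7 (2S)-5,7-bis(benzyloxy)-2-[4-(benzyloxy)phenyl]-4-(trimethylsilyloxy)-2H-chromene
Conditions: TMSOTf (1.3 equiv), Et3N (2 equiv), CH2Cl2, 0 °C; pentane trituration, used crude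
Reagents that add atoms: trimethylsilyl trifluoromethanesulfonate C[Si](C)(C)OS(=O)(=O)C(F)(F)F
Why: Soft enolisation silylates the carbonyl oxygen before the amine removes a C3''–H, so no free enolate forms and the retro-oxa-Michael opening that would racemise C2'' should be avoided.

**Step 5**
Reactants: 8 (E)-3-[4-(benzyloxy)phenyl]prop-2-enoic acid
Product: 9 1-(benzyloxy)-4-[(E)-2-bromoethenyl]benzene
Conditions: NBS (1.05 equiv), LiOAc (10 mol %), MeCN/H2O, rt, dark
Reagents that add atoms: N-bromosuccinimide O=C1CCC(=O)N1Br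
Why: Catalytic Hunsdiecker-type bromodecarboxylation works best on para-alkoxycinnamic acids and should give the E bromostyrene.

**Step 6**
Reactants: 7 (2S)-5,7-bis(benzyloxy)-2-[4-(benzyloxy)phenyl]-4-(trimethylsilyloxy)-2H-chromene; 9 1-(benzyloxy)-4-[(E)-2-bromoethenyl]benzene
Product: 11 (2S,3R)-5,7-bis(benzyloxy)-2-[4-(benzyloxy)phenyl]-3-[(E)-2-[4-(benzyloxy)phenyl]ethenyl]chroman-4-one, via tributyltin enolate 10 (not isolated)
Conditions: Pd2(dba)3 (2.5 mol %), P(t-Bu)3 (10 mol %), Bu3SnF (1.4 equiv), toluene, 80 °C; chromatography on neutralised silica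
Reagents that add atoms: tributyltin fluoride CCCC[Sn](CCCC)(CCCC)F (its tin stays only in intermediate 10)
Why: In this Stille-type α-alkenylation of a ketone tin enolate, fluoride moves the enolate from silicon to tin, zerovalent palladium inserts into the C–Br bond with retention of the E geometry, and reductive elimination forms C3''–Cα on the face away from the C2'' aryl group, giving the trans isomer, which is also the more stable one, under base-free conditions.

**Step 7**
Reactants: 12 4-(benzyloxy)-2-hydroxybenzaldehyde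
Product: 13 5-(benzyloxy)-2-(dimethoxymethyl)phenol
Conditions: HC(OMe)3 (3 equiv), PPTS (cat.), MeOH, rt; Et3N quench, concentrated and used at once
Reagents that add atoms: trimethyl orthoformate COC(OC)OC; methanol CO
Why: Acid-catalysed acetalisation is driven by the orthoformate as water scavenger, and the basic quench should keep the labile salicylaldehyde acetal intact until use.

**Step 8**
Reactants: 11 (2S,3R)-5,7-bis(benzyloxy)-2-[4-(benzyloxy)phenyl]-3-[(E)-2-[4-(benzyloxy)phenyl]ethenyl]chroman-4-one; 13 5-(benzyloxy)-2-(dimethoxymethyl)phenol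
Product: 15 (2S,3R)-5,7-bis(benzyloxy)-2-[4-(benzyloxy)phenyl]-3-{(2S,3S,4S)-7-(benzyloxy)-2-[4-(benzyloxy)phenyl]-4-methoxychroman-3-yl}chroman-4-one, via methoxy ortho-quinone methide 14 (not isolated)
Conditions: 3,3'-bis(2,4,6-triisopropylphenyl)-BINOL N-triflylphosphoramide (10 mol %; the enantiomer matched to 11), 13 (2 equiv, slow addition), 5 Å MS, CH2Cl2, −40 → 0 °C
Reagents that add atoms: none
Why: The strong chiral Brønsted acid expels methanol from 13 to give the protonated, hydrogen-bonded 4-methoxy ortho-quinone methide 14; its methide carbon (C4) is attacked by the alkene carbon remote from the aryl group (future C3) while the phenol oxygen closes onto the benzylic carbon (future C2) in an asynchronous inverse-demand [4+2] cycloaddition, the closest known reaction type being the acid-catalysed cycloaddition of salicylaldehyde acetals or ortho-hydroxybenzyl alcohols with anethole-type β-alkylstyrenes, including variants with chiral phosphoric-acid-type catalysts. Ring C of unit 1, a six-membered dihydropyran, is closed in this intermolecular [4+2] mode, with C4–C3 leading and O1–C2 following inside the ion pair. C3 is set by the alkene face: with the C3''–H bond eclipsing the alkene, C2'' and its aryl group block one face and the flat C4'' carbonyl side stays open, which leads to the required configuration, and the matched acid should reinforce this bias. C2 follows from C3 because the E geometry is carried suprafacially into the 2,3-trans relationship, and a stepwise closure through the 4-benzyloxybenzyl cation would give the same, more stable trans ring. C4 is expected 3,4-trans through reversible ionisation of the benzylic ether, but its configuration does not matter because it becomes the carbonyl carbon in step 9; the C3 descriptor reads S here and R after oxidation only because the CIP ranking of C4 changes. The step needs regio-, chemo- and face selectivity: the para-benzyloxy group polarises the alkene so that only the remote carbon attacks C4, the acyl-deactivated ring A of unit 2 and the benzyl ethers are poorer nucleophiles than the styrene, and the cold, base-free medium should keep the β,γ-unsaturated ketone out of conjugation.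

**Step 9**
Reactants: 15 the 4-methoxyflavan–flavanone of step 8
Product: 16 (2S,3R,2''S,3''R)-7,5'',7''-tris(benzyloxy)-2,2''-bis[4-(benzyloxy)phenyl]-[3,3''-bichroman]-4,4''-dione
Conditions: DDQ (1.5 equiv), CH2Cl2/pH 7 phosphate buffer, 0 °C → rt
Reagents that add atoms: water O
Why: C4 carries a 2,4-dioxygenated aryl group and a methoxy group, so DDQ should abstract hydride there as in the cleavage of a dimethoxybenzyl ether, and water then converts the methoxy oxocarbenium ion into the ketone with loss of methanol while the less activated C2 and C2'' aryl-ether positions stay intact.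

**Step 10**
Reactants: 16 the pentabenzyl biflavanone of step 9
Product: 17 (2S,3R,2''S,3''R)-7,5'',7''-trihydroxy-2,2''-bis(4-hydroxyphenyl)-[3,3''-bichroman]-4,4''-dione (CNP0138443.1)
Conditions: H2 (1 atm), 10% Pd/C, THF/MeOH, rt, stopped at full debenzylation
Reagents that add atoms: none
Why: Hydrogenolysis of aryl benzyl ethers under neutral conditions is routine for flavanones and should leave the two ketones, the C2–O bonds and the four enolisable or ring-opening-prone stereocentres untouched.

**Compound list**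
1 | 2',4',6'-trihydroxyacetophenone | CC(=O)c1c(O)cc(O)cc1O | starting material
2 | 1-[2,4-bis(benzyloxy)-6-hydroxyphenyl]ethanone | CC(=O)c1c(O)cc(OCc2ccccc2)cc1OCc1ccccc1 | intermediate
3 | (E)-1-[2,4-bis(benzyloxy)-6-hydroxyphenyl]-3-(dimethylamino)prop-2-en-1-one | CN(C)/C=C/C(=O)c1c(O)cc(OCc2ccccc2)cc1OCc1ccccc1 | intermediate (not isolated)
4 | 5,7-bis(benzyloxy)-4H-chromen-4-one | O=c1ccoc2cc(OCc3ccccc3)cc(OCc3ccccc3)c12 | intermediate
5 | 4-(benzyloxy)phenylboronic acid | OB(O)c1ccc(OCc2ccccc2)cc1 | starting material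
6 | (2S)-5,7-bis(benzyloxy)-2-[4-(benzyloxy)phenyl]chroman-4-one | O=C1C[C@@H](c2ccc(OCc3ccccc3)cc2)Oc2cc(OCc3ccccc3)cc(OCc3ccccc3)c12 | intermediate
7 | (2S)-5,7-bis(benzyloxy)-2-[4-(benzyloxy)phenyl]-4-(trimethylsilyloxy)-2H-chromene | C[Si](C)(C)OC1=C[C@@H](c2ccc(OCc3ccccc3)cc2)Oc2cc(OCc3ccccc3)cc(OCc3ccccc3)c12 | intermediate
8 | (E)-3-[4-(benzyloxy)phenyl]prop-2-enoic acid | OC(=O)/C=C/c1ccc(OCc2ccccc2)cc1 | starting material
9 | 1-(benzyloxy)-4-[(E)-2-bromoethenyl]benzene | Br/C=C/c1ccc(OCc2ccccc2)cc1 | intermediate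
10 | (2S)-5,7-bis(benzyloxy)-2-[4-(benzyloxy)phenyl]-4-(tributylstannyloxy)-2H-chromene | CCCC[Sn](CCCC)(CCCC)OC1=C[C@@H](c2ccc(OCc3ccccc3)cc2)Oc2cc(OCc3ccccc3)cc(OCc3ccccc3)c12 | intermediate (not isolated)
11 | (2S,3R)-5,7-bis(benzyloxy)-2-[4-(benzyloxy)phenyl]-3-[(E)-2-[4-(benzyloxy)phenyl]ethenyl]chroman-4-one | c1ccccc1COc1ccc(/C=C/[C@H]2C(=O)c3c(OCc4ccccc4)cc(OCc4ccccc4)cc3O[C@@H]2c2ccc(OCc3ccccc3)cc2)cc1 | intermediate
12 | 4-(benzyloxy)-2-hydroxybenzaldehyde | O=Cc1ccc(OCc2ccccc2)cc1O | starting material
13 | 5-(benzyloxy)-2-(dimethoxymethyl)phenol | COC(OC)c1ccc(OCc2ccccc2)cc1O | intermediate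
14 | (6E)-3-(benzyloxy)-6-(methoxymethylidene)cyclohexa-2,4-dien-1-one | CO/C=C1\C=CC(OCc2ccccc2)=CC1=O | intermediate (not isolated)
15 | (2S,3R)-5,7-bis(benzyloxy)-2-[4-(benzyloxy)phenyl]-3-{(2S,3S,4S)-7-(benzyloxy)-2-[4-(benzyloxy)phenyl]-4-methoxychroman-3-yl}chroman-4-one | CO[C@@H]1c2ccc(OCc3ccccc3)cc2O[C@H](c2ccc(OCc3ccccc3)cc2)[C@H]1[C@H]1C(=O)c2c(OCc3ccccc3)cc(OCc3ccccc3)cc2O[C@@H]1c1ccc(OCc2ccccc2)cc1 | intermediate
16 | (2S,3R,2''S,3''R)-7,5'',7''-tris(benzyloxy)-2,2''-bis[4-(benzyloxy)phenyl]-[3,3''-bichroman]-4,4''-dione | O=C1c2ccc(OCc3ccccc3)cc2O[C@H](c2ccc(OCc3ccccc3)cc2)[C@H]1[C@H]1C(=O)c2c(OCc3ccccc3)cc(OCc3ccccc3)cc2O[C@@H]1c1ccc(OCc2ccccc2)cc1 | intermediate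
17 | (2S,3R,2''S,3''R)-7,5'',7''-trihydroxy-2,2''-bis(4-hydroxyphenyl)-[3,3''-bichroman]-4,4''-dione | O=C1c2ccc(O)cc2O[C@H](c2ccc(O)cc2)[C@H]1[C@H]1C(=O)c2c(O)cc(O)cc2O[C@@H]1c1ccc(O)cc1 | target

**Step count**
Total: 10 steps. Longest linear sequence: 8 steps (1, 2, 3, 4, 6, 8, 9, 10).

**Steps most likely to fail**

Step 8. The doubly donor-stabilised methoxy quinone methide may react too slowly with the hindered, β-branched styrene, so that the double bond of 11 drifts into conjugation, or the two alkene faces may be poorly distinguished. The fallback lowers the oxidation level of the diene. It sets out from 12, which NaBH4 in MeOH should reduce to 5-(benzyloxy)-2-(hydroxymethyl)phenol F1. Under the same N-triflylphosphoramide (matched enantiomer), F1 should lose water to the parent, far more electrophilic ortho-quinone methide; its cycloaddition with 11 is the known reaction of ortho-hydroxybenzyl alcohols with styrenes. It should give (2S,3R)-5,7-bis(benzyloxy)-2-[4-(benzyloxy)phenyl]-3-{(2S,3R)-7-(benzyloxy)-2-[4-(benzyloxy)phenyl]chroman-3-yl}chroman-4-one F2. Benzylic oxidation of F2 at C4 with DDQ (1.1 equiv) in CH2Cl2/MeOH, as practised on flavans, should install the methoxy group and return to the route at 15.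

Step 6. The palladium enolate may lose a β-hydride to give the flavone, the new double bond may migrate into conjugation, or the enolate may open to the chalcone and erode C2''. The fallback replaces the cross-coupling by a vinyl-cation equivalent and metathesis, starting from 7. A Mukaiyama aldol addition to (phenylselanyl)acetaldehyde (BF3·OEt2, CH2Cl2, −78 °C) should give (2S,3R)-5,7-bis(benzyloxy)-2-[4-(benzyloxy)phenyl]-3-[1-hydroxy-2-(phenylselanyl)ethyl]chroman-4-one F3 as carbinol epimers. Treating F3 with MsCl/Et3N at −78 → 0 °C should eliminate the hydroxy selenide to (2S,3R)-5,7-bis(benzyloxy)-2-[4-(benzyloxy)phenyl]-3-ethenylchroman-4-one F4. Cross-metathesis of F4 with 1-(benzyloxy)-4-ethenylbenzene (second-generation Hoveyda–Grubbs catalyst, CH2Cl2, 40 °C) should then give the E-styryl compound and return to the route at 11.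

Step 9. Hydride abstraction may occur at C2 or C2'' instead of C4, or DDQ may go on to dehydrogenate a flavanone ring. The fallback separates hydrolysis from oxidation, starting from 15. Acid-mediated exchange of the benzylic methyl ether (TFA, THF/H2O, 0 °C → rt; the benzyl ethers are stable) should give (2S,3R)-5,7-bis(benzyloxy)-2-[4-(benzyloxy)phenyl]-3-{(2S,3S,4S)-7-(benzyloxy)-2-[4-(benzyloxy)phenyl]-4-hydroxychroman-3-yl}chroman-4-one F5, either C4 epimer being usable. Dess–Martin periodinane with NaHCO3 in CH2Cl2 should then oxidise the alcohol and return to the route at 16.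

**Further compounds**
F1 | step 8 | 5-(benzyloxy)-2-(hydroxymethyl)phenol | OCc1ccc(OCc2ccccc2)cc1O
F2 | step 8 | (2S,3R)-5,7-bis(benzyloxy)-2-[4-(benzyloxy)phenyl]-3-{(2S,3R)-7-(benzyloxy)-2-[4-(benzyloxy)phenyl]chroman-3-yl}chroman-4-one | C1c2ccc(OCc3ccccc3)cc2O[C@H](c2ccc(OCc3ccccc3)cc2)[C@H]1[C@H]1C(=O)c2c(OCc3ccccc3)cc(OCc3ccccc3)cc2O[C@@H]1c1ccc(OCc2ccccc2)cc1
F3 | step 6 | (2S,3R)-5,7-bis(benzyloxy)-2-[4-(benzyloxy)phenyl]-3-[1-hydroxy-2-(phenylselanyl)ethyl]chroman-4-one (carbinol epimers) | OC(C[Se]c1ccccc1)[C@H]1C(=O)c2c(OCc3ccccc3)cc(OCc3ccccc3)cc2O[C@@H]1c1ccc(OCc2ccccc2)cc1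
F4 | step 6 | (2S,3R)-5,7-bis(benzyloxy)-2-[4-(benzyloxy)phenyl]-3-ethenylchroman-4-one | C=C[C@H]1C(=O)c2c(OCc3ccccc3)cc(OCc3ccccc3)cc2O[C@@H]1c1ccc(OCc2ccccc2)cc1
F5 | step 9 | (2S,3R)-5,7-bis(benzyloxy)-2-[4-(benzyloxy)phenyl]-3-{(2S,3S,4S)-7-(benzyloxy)-2-[4-(benzyloxy)phenyl]-4-hydroxychroman-3-yl}chroman-4-one | O[C@@H]1c2ccc(OCc3ccccc3)cc2O[C@H](c2ccc(OCc3ccccc3)cc2)[C@H]1[C@H]1C(=O)c2c(OCc3ccccc3)cc(OCc3ccccc3)cc2O[C@@H]1c1ccc(OCc2ccccc2)cc1
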